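All runs come from a simulation with made-up constants, and the scatter is random.

It is tempting to read the ochre and blue plateaus as target matching the second substrate one for one, ochre's 39.6% beside a charge of 0.38 equiv, but teal, with 0.76 equiv, reads 34.1% at best.

| setting | ochre | teal | blue | Monday's | Thursday's |
|---|---|---|---|---|---|
| starting material | 45 mM | 45 mM | 45 mM | 45 mM | 45 mM |
| reagent | 1.1 equiv | 1.1 equiv | 1.5 equiv | 1.10 equiv | 2.20 equiv |
| second substrate | 0.38 equiv | 0.76 equiv | 0.50 equiv | 0.500 equiv | 1.00 equiv |
| catalyst | 10 mol% | 10 mol% | 10 mol% | 10 mol% | 10 mol% |
| remark | run made earlier | run made earlier | run made earlier |  |  |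
| time |  |  |  | 15 min | 15 min |

- ochre (time / min: target / %, starting material / %): 0.667: 16.7, 82.6; 1.00: 22.3, 76.9; 1.33: 26.8, 73.5; 2.00: 31.9, 67.6; 3.00: 36.8, 63.1; 5.00: 39.6, 59.8; 8.00: 39.6, 60.3
- teal (time / min: target / %, starting material / %): 0.667: 16.1, 83.9; 1.00: 21.1, 78.4; 1.33: 24.9, 75.3; 2.00: 30.0, 71.0; 3.00: 33.1, 67.6; 5.00: 34.1, 66.5; 8.00: 31.4, 68.9
- blue (time / min: target / %, starting material / %): 1.50: 34.8, 64.3; 3.00: 45.0, 54.4; 5.00: 48.1, 51.6; 6.00: 49.1, 50.8; 8.00: 49.5, 51.4

(standard deviation of a reading: 0.5 percentage points)

- the earlier runs were read with a standard deviation of 0.5 percentage points

* the flask that ends with the higher amount of target, in percent of the starting material charged, or "neither" when 2 percentage points or less lies between them (Monday's / Thursday's / neither)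
* final target, as a percentage of the starting material charged, in Monday's
* final target, as a percentage of the starting material charged, in Thursday's

So I look at the pair I can read. Target and starting material sum close to the whole charge in each run, and in teal target falls from 34.1% to 31.4% while starting material rises from 66.5% to 68.9%, so this step runs backward as well as forward.

That suggests counting turnovers. I assume that each target costs one reagent and each second substrate costs one reagent, and I count the second substrate as wholly spent. Reagent left, as a fraction of the starting material charged, is then the reagent charge minus the second substrate charge minus target. Blue's last reading gives the turnover quotient, a reaction quotient: target over starting material, divided by reagent left, 1.91. Ochre's last reading gives 2.03, which stands close to it. Teal is still moving, so I set it aside. Any second substrate still unspent makes these readings high, so I carry the lower one.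

Holding the quotient fixed and solving for target, my own reckoning gives 33.5% for Monday's and 55.3% for Thursday's. The gap of 22 points is wider than the margin.

The forecast also picks Thursday's, but with 49% and 82%, both higher than my figures , on the grounds that “Thursday has the same ratio, so it is not reagent-starved”.

Monday's ends at 33.9% and Thursday's at 52.7%, so Thursday's gives more.

    starting material + reagent + catalyst ⇌ catalyst + target (K = 36.0 /M, k = 26.0 /M²/s)
    second substrate + reagent + catalyst → catalyst + second product (k = 33.0 /M²/s)

At 15.0 min, Thursday's holds 0.691% of its second substrate and 30.9% of its reagent, and from that state the quotient is 1.63. For a neighbouring flask, which is Monday's with 1.90 equiv of reagent, the same count with 1.91 gives 60.3% of target, and that flask ends with 57.4%.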